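## Retrosynthetic overview

1. Target ⇒ break the C9'–isobutyl bond (1,6-addition of an isobutyl nucleophile to a p-quinone methide) and the C9'–aryl bond (aryllithium from 25 plus decalin aldehyde 17).
2. Aldehyde 17 ⇒ triol 15 ⇒ bis-epoxide 14 ⇒ Δ3,11-diene ester 13 ⇒ (reductive 1,3-transposition) enone ester 9.
3. Enone 9 ⇒ ring A closed by an intramolecular aldol condensation of 1,5-diketone 7 ⇒ Michael union of dihydrocarvone imine 5 with oxo-enoate 2.
4. Aryl block 25 ⇒ 1,3-dimethoxybenzene (bromination, C–H borylation/oxidation, double ortho-formylation, protection).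
5. Ring order: ring B comes from the chiral pool (dihydrocarvone), ring A is formed by the aldol closure, and the arene is bought and joined last.

Assumptions: Eudesmane numbering (C1–C15, C9' = benzylic carbon) and α/β face descriptors are used for the decalins. Commercial (+)-dihydrocarvone may be the usual C2-epimer mixture, since C2 is planarised in step 3. Centres formed as mixtures (C4/C5 in 8, C11 in 14, C9' in 27 and 28) are left open in the SMILES. The C9' configuration in step 18 rests on a conformational model, not on precedent for this exact substrate.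

## Route

**Fragment A: Michael acceptor**

Step 1
Reactants: 1 ethyl (E)-4-chloro-4-oxobut-2-enoate (ethyl fumaroyl chloride)
Product: 2 ethyl (E)-4-oxohex-2-enoate
Conditions: Et2Zn (0.6 equiv), Pd(PPh3)4 (2 mol %), toluene, 0 °C→rt
Reagents that add atoms: diethylzinc CC[Zn]CC
Why: Pd-catalysed acylation of an organozinc (Negishi acylation) turns the acid chloride into the ethyl ketone without touching the ester or the electron-poor alkene, so the E geometry is kept.

**Fragment B: decalin aldehyde**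

Step 2
Reactants: 3 (+)-dihydrocarvone; 4 (R)-1-phenylethylamine
Product: 5 (2R,5R)-2-methyl-N-[(1R)-1-phenylethyl]-5-(prop-1-en-2-yl)cyclohexan-1-imine
Conditions: p-TsOH (cat.), toluene, reflux, Dean–Stark; used crude
Reagents that add atoms: none
Why: Acid-catalysed imine condensation with azeotropic water removal installs the chiral auxiliary, and the C5 centre of the ring (future C7) is untouched.

Step 3
Reactants: 5 imine; 2 ethyl (E)-4-oxohex-2-enoate
Product: 7 ethyl (2R)-2-[(1S,4R)-1-methyl-2-oxo-4-(prop-1-en-2-yl)cyclohexyl]-4-oxohexanoate, via Michael adduct imine 6 (not isolated)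
Conditions: THF, 0→40 °C, 3 d; then 10 % aq AcOH, rt
Reagents that add atoms: water O
Why: Aza-ene-type Michael addition of the secondary enamine tautomer (d'Angelo chiral-imine method): the (R)-auxiliary directs attack to the face that puts the C10 methyl cis to the isopropenyl group (10S), bonding occurs at the alkene carbon β to the ketone, and the compact chair-like transition state with the (E)-acceptor sets C1 (the later 1β substituent).

Step 4
Reactants: 7 diketo ester
Product: 9 ethyl 3-oxoeudesma-4,11-diene-1β-carboxylate (1R,7R,10S), via aldol ketol 8 (not isolated)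
Conditions: NaOEt (0.3 equiv), EtOH, 0 °C→rt
Reagents that add atoms: none
Why: Key ring closure: the ethyl-ketone enolate (C4) adds to the ring ketone (C5) in an intramolecular aldol reaction (second half of a Robinson annulation) and the ketol dehydrates to the tetrasubstituted enone; catalytic ethoxide at low temperature leaves C1, C7 and C10 unchanged.

Step 5
Reactants: 9 enone ester
Product: 10 ethyl 3β-hydroxyeudesma-4,11-diene-1β-carboxylate (3S)
Conditions: NaBH4, CeCl3·7H2O, MeOH, −78→−40 °C
Reagents that add atoms: none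
Why: Luche 1,2-reduction; hydride enters axially from the α face, anti to the angular methyl, giving the pseudo-equatorial 3β-alcohol and sparing the ester and isopropenyl group.

Step 6
Reactants: 10 allylic alcohol
Product: 13 ethyl 5α-eudesma-3,11-diene-1β-carboxylate, via N-allyl sulfonylhydrazine 11 (not isolated), via allylic diazene 12 (not isolated)
Conditions: 2-nitrobenzenesulfonylhydrazide (NBSH), PPh3, DEAD, N-methylmorpholine, −30 °C→rt
Reagents that add atoms: none
Why: Myers reductive 1,3-transposition: Mitsunobu displacement inverts C3 (3β-OH → 3α-N), loss of sulfinic acid gives the 3α-diazene, and its retro-ene loss of N2 delivers H suprafacially to C5 on the α face, which sets the trans ring fusion and moves the alkene to C3=C4.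

Step 7
Reactants: 13 diene ester
Product: 14 ethyl 3α,4α:11,12-diepoxy-5α-eudesmane-1β-carboxylate (C11 epimers)
Conditions: mCPBA (2.3 equiv), NaHCO3, CH2Cl2, 0 °C
Reagents that add atoms: mCPBA O=C(OO)c1cccc(Cl)c1
Why: Prilezhaev epoxidation of both alkenes; the axial C10 methyl blocks the β face of ring A, so the ring epoxide forms on the α face, and the C11 configuration is irrelevant because it is erased in step 8.

Step 8
Reactants: 14 bis-epoxide ester
Product: 15 1β-(hydroxymethyl)-5α-eudesmane-4α,11-diol (1R,4R,5R,7R,10S)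
Conditions: LiAlH4 (excess), THF, 0 °C→reflux; Fieser work-up
Reagents that add atoms: none
Why: Hydride opens each epoxide by SN2 attack at its less substituted carbon (C3 and C12), so the oxygen stays on C4 (α, methyl β) and on C11, while the ester is reduced to the primary alcohol.

Step 9
Reactants: 15 triol
Product: 16 1β-(triethylsilyloxymethyl)-4α,11-bis(triethylsilyloxy)-5α-eudesmane
Conditions: TESOTf (3.6 equiv), 2,6-lutidine, CH2Cl2, 0 °C→rt
Reagents that add atoms: triethylsilyl triflate CC[Si](CC)(CC)OS(=O)(=O)C(F)(F)F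
Why: Silyl triflate is reactive enough to silylate both tertiary alcohols, which must be masked before the organolithium and acylation chemistry of step 17.

Step 10
Reactants: 16 tris-TES ether
Product: 17 4α,11-bis(triethylsilyloxy)-5α-eudesmane-1β-carbaldehyde
Conditions: (COCl)2 (4 equiv), DMSO (8 equiv), CH2Cl2, −78→−30 °C; Et3N, −78 °C→rt
Reagents that add atoms: none
Why: Swern conditions cleave and oxidise a primary TES ether directly while the hindered tertiary TES ethers survive; the equatorial 1β-aldehyde is also the thermodynamically preferred C1 epimer, so C1 is not eroded.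

**Fragment C: aryl block**

Step 11
Reactants: 18 1,3-dimethoxybenzene
Product: 20 2-bromo-1,3-dimethoxybenzene, via 2,6-dimethoxyphenyllithium 19 (not isolated)
Conditions: n-BuLi, THF, 0 °C→rt; BrCH2CH2Br, −78 °C→rt
Reagents that add atoms: 1,2-dibromoethane BrCCBr
Why: Directed ortho-metalation occurs only between the two methoxy groups, and the aryllithium is brominated by the vicinal dibromide.

Step 12
Reactants: 20 2-bromo-1,3-dimethoxybenzene
Product: 21 2-(4-bromo-3,5-dimethoxyphenyl)-4,4,5,5-tetramethyl-1,3,2-dioxaborolane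
Conditions: [Ir(OMe)(cod)]2 (1.5 mol %), dtbpy (3 mol %), B2pin2 (1.0 equiv), THF, 80 °C
Reagents that add atoms: bis(pinacolato)diboron CC1(C)OB(OC1(C)C)B1OC(C)(C)C(C)(C)O1
Why: Sterically controlled iridium-catalysed C–H borylation functionalises the only C–H with no ortho substituent (C5, para to Br), and aryl bromides are tolerated.

Step 13
Reactants: 21 aryl boronate
Product: 22 4-bromo-3,5-dimethoxyphenol
Conditions: Oxone, acetone/H2O, 0 °C→rt
Reagents that add atoms: Oxone (potassium peroxymonosulfate) [K+].[O-]S(=O)(=O)OO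
Why: Oxidative 1,2-aryl migration from boron to oxygen converts the boronate to the phenol, giving the one oxygen that differs from the two methyl ethers.

Step 14
Reactants: 22 4-bromo-3,5-dimethoxyphenol
Product: 23 5-bromo-2-hydroxy-4,6-dimethoxybenzene-1,3-dicarbaldehyde
Conditions: hexamethylenetetramine (5 equiv), TFA, 90 °C; then 3 M HCl, 60 °C
Reagents that add atoms: hexamethylenetetramine C1N2CN3CN1CN(C2)C3; water O
Why: Duff reaction: the para position is blocked by bromine, so both strongly activated ortho positions of the phenol are formylated.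

Step 15
Reactants: 23 phenol dialdehyde
Product: 24 5-bromo-2-(tert-butyldimethylsilyloxy)-4,6-dimethoxybenzene-1,3-dicarbaldehyde
Conditions: TBSOTf (1.3 equiv), 2,6-lutidine, CH2Cl2, 0 °C
Reagents that add atoms: tert-butyldimethylsilyl triflate CC(C)(C)[Si](C)(C)OS(=O)(=O)C(F)(F)F
Why: Silyl triflate overcomes the chelated, hindered phenol and installs the fluoride-labile group that later triggers quinone methide formation.

Step 16
Reactants: 24 silyl ether dialdehyde
Product: 25 [4-bromo-2,6-bis(1,3-dioxolan-2-yl)-3,5-dimethoxyphenoxy](tert-butyl)dimethylsilane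
Conditions: TMSOCH2CH2OTMS (3 equiv), TMSOTf (5 mol %), CH2Cl2, −78→−20 °C; pyridine quench
Reagents that add atoms: 1,2-bis(trimethylsilyloxy)ethane C[Si](C)(C)OCCO[Si](C)(C)C
Why: Noyori acetalisation under aprotic conditions masks both aldehydes as dioxolanes, which are stable to organolithium, fluoride and Grignard reagents, without cleaving the aryl silyl ether.

**Union and endgame**

Step 17
Reactants: 25 aryl bromide (1.3 equiv); 17 decalin aldehyde
Product: 28 [2,6-dimethoxy-3,5-bis(1,3-dioxolan-2-yl)-4-(tert-butyldimethylsilyloxy)phenyl][4α,11-bis(triethylsilyloxy)-5α-eudesman-1β-yl]methyl acetate (C9' epimers), via aryllithium 26 (not isolated), via lithium alkoxide 27 (not isolated)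
Conditions: t-BuLi (2.6 equiv), Et2O, −78 °C; 17, −78→−30 °C; Ac2O (4 equiv), −30→0 °C
Reagents that add atoms: acetic anhydride CC(=O)OC(C)=O
Why: Bromine–lithium exchange gives an aryllithium flanked by two methoxy groups that adds 1,2 to the aldehyde, and trapping the alkoxide as the acetate installs the leaving group; the C9' mixture is irrelevant because C9' is planarised in step 18.

Step 18
Reactants: 28 benzylic acetate
Product: 30 4-[(1S)-1-(4α,11-bis(triethylsilyloxy)-5α-eudesman-1β-yl)-3-methylbutyl]-2,6-bis(1,3-dioxolan-2-yl)-3,5-dimethoxyphenol, via p-quinone methide 29 (not isolated)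
Conditions: TBAT (1.2 equiv), THF, −40→0 °C; then i-BuMgCl (4 equiv), CuBr·SMe2 (20 mol %), −78→−30 °C; aq NH4Cl
Reagents that add atoms: isobutylmagnesium chloride CC(C)C[Mg]Cl
Why: Fluoride frees the para-phenoxide, which expels acetate (1,6-elimination) to a p-quinone methide, and copper-catalysed 1,6-conjugate addition of the isobutyl group re-aromatises the ring; allylic 1,3-strain with the ortho-methoxy group holds C1–H in the methide plane, so the nucleophile should attack the face opposite the quaternary C10 and give (S)-C9'.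

Step 19
Reactants: 30 phenol adduct
Product: 31 5-[(1S)-1-(4α,11-dihydroxy-5α-eudesman-1β-yl)-3-methylbutyl]-2-hydroxy-4,6-dimethoxybenzene-1,3-dicarbaldehyde
Conditions: 1 M aq HCl/THF (1:3), rt
Reagents that add atoms: water O
Why: Mild aqueous acid hydrolyses both aryl dioxolanes and both tertiary TES ethers, while the tertiary alcohols do not ionise under these dilute conditions at room temperature.

Step 20
Reactants: 31 di-O-methyl dialdehyde
Product: 32 target
Conditions: NaSEt (10 equiv), DMF, 110 °C; then 1 M HCl work-up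
Reagents that add atoms: none
Why: SN2 demethylation by thiolate cleaves the two methyl ethers, each activated by an ortho formyl group, under basic conditions that spare the tertiary alcohols, the aldehydes (no α-hydrogens) and all stereocentres.

## Compound list

1 | ethyl (E)-4-chloro-4-oxobut-2-enoate | CCOC(=O)/C=C/C(Cl)=O | starting material
2 | ethyl (E)-4-oxohex-2-enoate | CCC(=O)/C=C/C(=O)OCC | intermediate
3 | (+)-dihydrocarvone, (2R,5R)-2-methyl-5-(prop-1-en-2-yl)cyclohexan-1-one | C[C@@H]1CC[C@H](CC1=O)C(C)=C | starting material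
4 | (R)-1-phenylethylamine | C[C@@H](N)c1ccccc1 | starting material
5 | (2R,5R)-2-methyl-N-[(1R)-1-phenylethyl]-5-(prop-1-en-2-yl)cyclohexan-1-imine | C[C@@H]1CC[C@H](CC1=N[C@H](C)c1ccccc1)C(C)=C | intermediate
6 | Michael adduct imine (N-[(R)-1-phenylethyl] imine of 7) | CCC(=O)C[C@@H](C(=O)OCC)[C@]1(C)CC[C@@H](C(C)=C)CC1=N[C@H](C)c1ccccc1 | intermediate (not isolated)
7 | ethyl (2R)-2-[(1S,4R)-1-methyl-2-oxo-4-(prop-1-en-2-yl)cyclohexyl]-4-oxohexanoate | CCC(=O)C[C@@H](C(=O)OCC)[C@]1(C)CC[C@@H](C(C)=C)CC1=O | intermediate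
8 | ethyl 5-hydroxy-3-oxoeudesm-11-ene-1β-carboxylate (aldol ketol, C4/C5 mixture) | CCOC(=O)[C@@H]1CC(=O)C(C)C2(O)C[C@H](C(C)=C)CC[C@]21C | intermediate (not isolated)
9 | ethyl 3-oxoeudesma-4,11-diene-1β-carboxylate (1R,7R,10S) | CCOC(=O)[C@@H]1CC(=O)C(C)=C2C[C@H](C(C)=C)CC[C@]21C | intermediate
10 | ethyl 3β-hydroxyeudesma-4,11-diene-1β-carboxylate | CCOC(=O)[C@@H]1C[C@H](O)C(C)=C2C[C@H](C(C)=C)CC[C@]21C | intermediate
11 | ethyl 3α-[1-(2-nitrophenylsulfonyl)hydrazin-1-yl]eudesma-4,11-diene-1β-carboxylate | CCOC(=O)[C@@H]1C[C@@H](N(N)S(=O)(=O)c3ccccc3[N+](=O)[O-])C(C)=C2C[C@H](C(C)=C)CC[C@]21C | intermediate (not isolated)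
12 | ethyl 3α-diazenyleudesma-4,11-diene-1β-carboxylate | CCOC(=O)[C@@H]1C[C@@H](N=N)C(C)=C2C[C@H](C(C)=C)CC[C@]21C | intermediate (not isolated)
13 | ethyl 5α-eudesma-3,11-diene-1β-carboxylate | CCOC(=O)[C@@H]1CC=C(C)[C@@H]2C[C@H](C(C)=C)CC[C@]21C | intermediate
14 | ethyl 3α,4α:11,12-diepoxy-5α-eudesmane-1β-carboxylate (C11 epimers) | CCOC(=O)[C@@H]1C[C@H]3O[C@@]3(C)[C@@H]2C[C@H](C4(C)CO4)CC[C@]21C | intermediate
15 | 1β-(hydroxymethyl)-5α-eudesmane-4α,11-diol | OC[C@@H]1CC[C@@](C)(O)[C@@H]2C[C@H](C(C)(C)O)CC[C@]21C | intermediate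
16 | 1β-(triethylsilyloxymethyl)-4α,11-bis(triethylsilyloxy)-5α-eudesmane | CC[Si](CC)(CC)OC[C@@H]1CC[C@@](C)(O[Si](CC)(CC)CC)[C@@H]2C[C@H](C(C)(C)O[Si](CC)(CC)CC)CC[C@]21C | intermediate
17 | 4α,11-bis(triethylsilyloxy)-5α-eudesmane-1β-carbaldehyde | O=C[C@@H]1CC[C@@](C)(O[Si](CC)(CC)CC)[C@@H]2C[C@H](C(C)(C)O[Si](CC)(CC)CC)CC[C@]21C | intermediate
18 | 1,3-dimethoxybenzene | COc1cccc(OC)c1 | starting material
19 | 2,6-dimethoxyphenyllithium | COc1cccc(OC)c1[Li] | intermediate (not isolated)
20 | 2-bromo-1,3-dimethoxybenzene | COc1cccc(OC)c1Br | intermediate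
21 | 2-(4-bromo-3,5-dimethoxyphenyl)-4,4,5,5-tetramethyl-1,3,2-dioxaborolane | COc1cc(B2OC(C)(C)C(C)(C)O2)cc(OC)c1Br | intermediate
22 | 4-bromo-3,5-dimethoxyphenol | COc1cc(O)cc(OC)c1Br | intermediate
23 | 5-bromo-2-hydroxy-4,6-dimethoxybenzene-1,3-dicarbaldehyde | COc1c(Br)c(OC)c(C=O)c(O)c1C=O | intermediate
24 | 5-bromo-2-(tert-butyldimethylsilyloxy)-4,6-dimethoxybenzene-1,3-dicarbaldehyde | COc1c(Br)c(OC)c(C=O)c(O[Si](C)(C)C(C)(C)C)c1C=O | intermediate
25 | [4-bromo-2,6-bis(1,3-dioxolan-2-yl)-3,5-dimethoxyphenoxy](tert-butyl)dimethylsilane | COc1c(Br)c(OC)c(C2OCCO2)c(O[Si](C)(C)C(C)(C)C)c1C1OCCO1 | intermediate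
26 | aryllithium from 25 | COc1c([Li])c(OC)c(C2OCCO2)c(O[Si](C)(C)C(C)(C)C)c1C1OCCO1 | intermediate (not isolated)
27 | lithium alkoxide of the aryl(eudesman-1β-yl)methanol (C9' epimers) | [Li]OC(c1c(OC)c(C2OCCO2)c(O[Si](C)(C)C(C)(C)C)c(C2OCCO2)c1OC)[C@@H]1CC[C@@](C)(O[Si](CC)(CC)CC)[C@@H]2C[C@H](C(C)(C)O[Si](CC)(CC)CC)CC[C@]21C | intermediate (not isolated)
28 | aryl(eudesman-1β-yl)methyl acetate (C9' epimers) | CC(=O)OC(c1c(OC)c(C2OCCO2)c(O[Si](C)(C)C(C)(C)C)c(C2OCCO2)c1OC)[C@@H]1CC[C@@](C)(O[Si](CC)(CC)CC)[C@@H]2C[C@H](C(C)(C)O[Si](CC)(CC)CC)CC[C@]21C | intermediate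
29 | p-quinone methide (4-alkylidene-3,5-dimethoxy-2,6-bis(1,3-dioxolan-2-yl)cyclohexa-2,5-dien-1-one) | COC1=C(C2OCCO2)C(=O)C(C2OCCO2)=C(OC)C1=C[C@@H]1CC[C@@](C)(O[Si](CC)(CC)CC)[C@@H]2C[C@H](C(C)(C)O[Si](CC)(CC)CC)CC[C@]21C | intermediate (not isolated)
30 | 4-[(1S)-1-(4α,11-bis(triethylsilyloxy)-5α-eudesman-1β-yl)-3-methylbutyl]-2,6-bis(1,3-dioxolan-2-yl)-3,5-dimethoxyphenol | CC(C)C[C@H](c1c(OC)c(C2OCCO2)c(O)c(C2OCCO2)c1OC)[C@@H]1CC[C@@](C)(O[Si](CC)(CC)CC)[C@@H]2C[C@H](C(C)(C)O[Si](CC)(CC)CC)CC[C@]21C | intermediate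
31 | 5-[(1S)-1-(4α,11-dihydroxy-5α-eudesman-1β-yl)-3-methylbutyl]-2-hydroxy-4,6-dimethoxybenzene-1,3-dicarbaldehyde | CC(C)C[C@H](c1c(OC)c(C=O)c(O)c(C=O)c1OC)[C@@H]1CC[C@@](C)(O)[C@@H]2C[C@H](C(C)(C)O)CC[C@]21C | intermediate
32 | target | CC(C)C[C@H](c1c(O)c(C=O)c(O)c(C=O)c1O)[C@@H]1CC[C@@](C)(O)[C@@H]2C[C@H](C(C)(C)O)CC[C@]21C | target

## Step count and risk

Total step count: 20 (fragment A 1, fragment B 9, fragment C 6, union and endgame 4).

Longest linear sequence: 13 steps (steps 2–10 and 17–20 from 3; equally steps 1, 3–10 and 17–20 from 1), which is 65 % of the total.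

Three steps most likely to fail:

Step 3 (chiral-imine Michael addition to the β-substituted acceptor 2; reactivity, regiochemistry and the C1/C10 outcome all rest on analogy). The fallback sets out from imine 5 and comes back at enone ester 9. Imine 5 is combined with the sp-hybridised, less hindered acceptor ethyl 4-oxohex-2-ynoate F1 (from ethyl propiolate, LiHMDS, then N-methoxy-N-methylpropanamide). The aza-ene addition gives the alkenyl adduct imine F2, and aqueous acetic acid releases the ene-dione ester F3. NaOEt in EtOH equilibrates the alkene geometry and closes ring A by the same intramolecular aldol condensation, through the ketol F4, to the cross-conjugated dienone ester F5. Conjugate reduction of the doubly activated C1=C2 bond (L-Selectride, THF, −78 °C, then 2,6-di-tert-butylphenol) adds hydride at C2 and protonates the ester enolate at C1 from the α face, anti to the angular methyl, which gives 9. In this variant C1 is set by the reduction and not by the aza-ene transition state.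

Step 6 (Mitsunobu step of the Myers transposition on a hindered allylic alcohol next to a tetrasubstituted alkene). The fallback sets out from allylic alcohol 10 and comes back at diene ester 13. Alcohol 10 is formylated (formic acetic anhydride, pyridine) to the 3β-formate F6. Pd(OAc)2/n-Bu3P (cat.) in THF at rt→60 °C (Tsuji–Mandai hydrogenolysis) then ionises the formate with inversion, so palladium sits on the α face, and after loss of CO2 the hydride is delivered from palladium to the more substituted terminus C5 on that face. This gives the same 5α-H, Δ3 product 13 without any Mitsunobu displacement.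

Step 18 (quinone methide formation and 1,6-addition; the methide may tautomerise and the C9' selectivity is model-based). The fallback sets out from aldehyde 17 and comes back at target 32 through a cationic manifold with late formylation. 2,4,6-Trimethoxyphenyllithium F7 (from commercial 1,3,5-trimethoxybenzene and n-BuLi) adds to 17 to give the carbinol F8. BF3·OEt2 at −78 °C ionises F8 to the trimethoxybenzylic cation, which is trapped by methallyltrimethylsilane on the face opposite C10 to give the methallyl compound F9. Hydrogenation (H2, Pd/C) gives the isobutyl compound F10, and NBS (2 equiv) gives the dibromide F11. Double bromine–lithium exchange (t-BuLi) and DMF give the dialdehyde F12, 1 M HCl/THF removes the TES ethers to give the diol F13, and thiolate demethylation as in step 20 (three methyl ethers) gives 32. This route shares the facial model of step 18, so it answers a failure of the quinone methide chemistry, not a wrong C9' configuration.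

## Further compounds

F1 | step 3 | ethyl 4-oxohex-2-ynoate | CCC(=O)C#CC(=O)OCC
F2 | step 3 | alkenyl adduct imine (N-[(R)-1-phenylethyl] imine of F3, E/Z) | CCC(=O)C=C(C(=O)OCC)[C@]1(C)CC[C@@H](C(C)=C)CC1=N[C@H](C)c1ccccc1
F3 | step 3 | ethyl 2-[(1S,4R)-1-methyl-2-oxo-4-(prop-1-en-2-yl)cyclohexyl]-4-oxohex-2-enoate (E/Z) | CCC(=O)C=C(C(=O)OCC)[C@]1(C)CC[C@@H](C(C)=C)CC1=O
F4 | step 3 | ethyl 5-hydroxy-3-oxoeudesma-1,11-diene-1-carboxylate (ketol, C4/C5 mixture) | CCOC(=O)C1=CC(=O)C(C)C2(O)C[C@H](C(C)=C)CC[C@]21C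
F5 | step 3 | ethyl 3-oxoeudesma-1,4,11-triene-1-carboxylate | CCOC(=O)C1=CC(=O)C(C)=C2C[C@H](C(C)=C)CC[C@]21C
F6 | step 6 | ethyl 3β-(formyloxy)eudesma-4,11-diene-1β-carboxylate | CCOC(=O)[C@@H]1C[C@H](OC=O)C(C)=C2C[C@H](C(C)=C)CC[C@]21C
F7 | step 18 | 2,4,6-trimethoxyphenyllithium | COc1cc(OC)c([Li])c(OC)c1
F8 | step 18 | (2,4,6-trimethoxyphenyl)[4α,11-bis(triethylsilyloxy)-5α-eudesman-1β-yl]methanol (C9' epimers) | OC(c1c(OC)cc(OC)cc1OC)[C@@H]1CC[C@@](C)(O[Si](CC)(CC)CC)[C@@H]2C[C@H](C(C)(C)O[Si](CC)(CC)CC)CC[C@]21C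
F9 | step 18 | 2-[(1S)-1-(4α,11-bis(triethylsilyloxy)-5α-eudesman-1β-yl)-3-methylbut-3-enyl]-1,3,5-trimethoxybenzene | CC(=C)C[C@H](c1c(OC)cc(OC)cc1OC)[C@@H]1CC[C@@](C)(O[Si](CC)(CC)CC)[C@@H]2C[C@H](C(C)(C)O[Si](CC)(CC)CC)CC[C@]21C
F10 | step 18 | 2-[(1S)-1-(4α,11-bis(triethylsilyloxy)-5α-eudesman-1β-yl)-3-methylbutyl]-1,3,5-trimethoxybenzene | CC(C)C[C@H](c1c(OC)cc(OC)cc1OC)[C@@H]1CC[C@@](C)(O[Si](CC)(CC)CC)[C@@H]2C[C@H](C(C)(C)O[Si](CC)(CC)CC)CC[C@]21C
F11 | step 18 | 2,4-dibromo-6-[(1S)-1-(4α,11-bis(triethylsilyloxy)-5α-eudesman-1β-yl)-3-methylbutyl]-1,3,5-trimethoxybenzene | CC(C)C[C@H](c1c(OC)c(Br)c(OC)c(Br)c1OC)[C@@H]1CC[C@@](C)(O[Si](CC)(CC)CC)[C@@H]2C[C@H](C(C)(C)O[Si](CC)(CC)CC)CC[C@]21C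
F12 | step 18 | 5-[(1S)-1-(4α,11-bis(triethylsilyloxy)-5α-eudesman-1β-yl)-3-methylbutyl]-2,4,6-trimethoxybenzene-1,3-dicarbaldehyde | CC(C)C[C@H](c1c(OC)c(C=O)c(OC)c(C=O)c1OC)[C@@H]1CC[C@@](C)(O[Si](CC)(CC)CC)[C@@H]2C[C@H](C(C)(C)O[Si](CC)(CC)CC)CC[C@]21C
F13 | step 18 | 5-[(1S)-1-(4α,11-dihydroxy-5α-eudesman-1β-yl)-3-methylbutyl]-2,4,6-trimethoxybenzene-1,3-dicarbaldehyde | CC(C)C[C@H](c1c(OC)c(C=O)c(OC)c(C=O)c1OC)[C@@H]1CC[C@@](C)(O)[C@@H]2C[C@H](C(C)(C)O)CC[C@]21C
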